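**Retrosynthetic overview**
- The 7-OH is unmasked last by O-debenzylation of a 7-O-benzyl flavonol.
- The pyranone ring is the only ring made (both benzene rings are bought). It is closed by phenoxide O1–C2 bond formation with the C3–OH installed in the same pot: Claisen–Schmidt condensation, then Algar–Flynn–Oyamada oxidation of a 2'-hydroxyacetophenone with a benzaldehyde.
- A-ring ketone: 2',4'-dihydroxy-6'-methoxyacetophenone, by 4'-O-benzylation, Elbs C5'–O hydroxylation and 5'-O-methylation.
- B-ring aldehyde: half-reduction of an (S)-hydroxy nitrile. Its C–O bond and its stereocentre come from a catalytic enantioselective anti-Markovnikov hydration (CuH hydroboration, then oxidation) of a 1,1-disubstituted alkene.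
- That alkene: Negishi coupling of 3-bromo-4-methoxybenzonitrile with the zinc reagent of 4-bromo-2-methylbut-1-ene.

Assumption: 2 and 9 are taken as catalogue chemicals; primed locants refer to the acetophenone/chalcone A ring (C1' carries the carbonyl group).

**Route**

Step 1
Reactants: 1 3-bromo-4-methoxybenzonitrile; 2 4-bromo-2-methylbut-1-ene
Product: 4 4-methoxy-3-(3-methylbut-3-en-1-yl)benzonitrile, via homoallylzinc bromide 3 (not isolated)
Conditions: 2, Zn dust, LiCl, THF, 50 °C (cat. BrCH2CH2Br/TMSCl activation); then 1, Pd(OAc)2 (1 mol%), SPhos (2 mol%), THF, 25 °C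
Reagents that add atoms: zinc, [Zn] (stays only in intermediate 3; no reagent atoms remain in 4)
Why: LiCl-mediated zinc insertion into the primary bromide gives a homoallylzinc reagent that tolerates the nitrile, and Pd/SPhos Negishi cross-coupling at the C–Br bond of 1 outruns β-hydride elimination, so the terminal 1,1-disubstituted alkene arrives intact.

Step 2
Reactants: 4 4-methoxy-3-(3-methylbut-3-en-1-yl)benzonitrile
Product: 6 3-[(3S)-4-hydroxy-3-methylbutyl]-4-methoxybenzonitrile, via alkyl pinacolboronate 5 (not isolated)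
Conditions: Cu(OAc)2 (3 mol%), L* (3.3 mol%), HBpin (1.5 equiv), THF, 25 °C; then NaBO3·4H2O, THF/H2O, 25 °C. L* is the proposed cleft ligand: a SEGPHOS-type biaryl bisphosphine in which each phosphorus carries two 3,5-bis(3,5-di-tert-butylphenyl)phenyl (m-terphenyl) groups, used as the antipode that delivers hydride to the Si face of the internal alkene carbon.
Reagents that add atoms: pinacolborane, CC1(C)OBOC1(C)C (boron of intermediate 5 only); sodium perborate, [Na+].[Na+].O[B-]1(O)OO[B-](O)(O)OO1 (hydroxyl oxygen of 6)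
Why: Proposed new method: enantioselective CuH-catalysed anti-Markovnikov hydroboration of a 2-methyl-1-alkene whose second substituent is an unbranched 2-arylethyl chain, followed by C–B to C–O oxidation in the same pot — L*Cu–H (from Cu(OAc)2/HBpin) adds syn across the alkene with Cu at the terminal carbon and H at C3, the m-terphenyl cleft of L* holding the arylethyl arm by dispersion and π-contacts that a methyl group cannot make, so that hydride goes to the Si face of C3 (enantio-determining), σ-bond metathesis with HBpin then releases boronate 5 and CuH, and perborate oxidation (boron-to-oxygen 1,2-shift, stereocentre untouched because it is β to boron) forms the C–O bond of (S)-6 (the CIP label changes from R in 5 to S in 6 without any change in geometry); the closest known reaction type is bisphosphine–CuH hydroboration/hydroamination of 1,1-disubstituted alkenes whose two substituents differ strongly in size (aryl/alkyl or branched alkyl/methyl), whereas methyl against a linear chain has not been shown at useful ee; the ligand antipode is fixed after the first run by Mosher-ester comparison with authentic (S)-6.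

Step 3
Reactants: 6 3-[(3S)-4-hydroxy-3-methylbutyl]-4-methoxybenzonitrile
Product: 8 3-[(3S)-4-hydroxy-3-methylbutyl]-4-methoxybenzaldehyde, via bis(diisobutylaluminio) aldimine 7 (not isolated)
Conditions: DIBAL-H (2.5 equiv), CH2Cl2, −78 → −40 °C; then 1 M HCl, 0 °C
Reagents that add atoms: diisobutylaluminium hydride, CC(C)C[AlH]CC(C)C (Al and isobutyl groups of intermediate 7 only); water, O (aldehyde oxygen of 8)
Why: DIBAL-H (one equivalent is consumed by the alcohol as its alkoxide) adds once to the aryl nitrile to give an N-aluminated aldimine that is stable at low temperature and is hydrolysed to the aldehyde on acidic work-up (nitrile half-reduction), the remote stereocentre being untouched.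

Step 4
Reactants: 9 2',4'-dihydroxy-6'-methoxyacetophenone
Product: 10 4'-(benzyloxy)-2'-hydroxy-6'-methoxyacetophenone
Conditions: BnBr (1.05 equiv), K2CO3 (1.2 equiv), acetone, reflux
Reagents that add atoms: benzyl bromide, BrCc1ccccc1
Why: The 4'-OH (para to the acetyl group, not hydrogen-bonded) is far more acidic and nucleophilic than the chelated 2'-OH, so Williamson etherification with one equivalent of BnBr is selective.

Step 5
Reactants: 10 4'-(benzyloxy)-2'-hydroxy-6'-methoxyacetophenone
Product: 12 4'-(benzyloxy)-2',5'-dihydroxy-6'-methoxyacetophenone, via aryl potassium sulfate 11 (not isolated)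
Conditions: K2S2O8 (1.1 equiv), 10% aq KOH/pyridine, 0 → 20 °C, 24 h; acidify to pH 5 and extract unreacted 10; then conc. HCl, 90 °C, 1 h, N2
Reagents that add atoms: potassium peroxodisulfate, [K+].[K+].[O-]S(=O)(=O)OOS(=O)(=O)[O-]
Why: Elbs persulfate oxidation: the phenoxide of 10 attacks peroxodisulfate through the carbon para to the phenoxide oxygen (C5', the only free para position), giving aryl sulfate 11, which acid hydrolyses to the hydroquinone, so the C5'–O bond is formed with unambiguous regiochemistry.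

Step 6
Reactants: 12 4'-(benzyloxy)-2',5'-dihydroxy-6'-methoxyacetophenone
Product: 13 4'-(benzyloxy)-2'-hydroxy-5',6'-dimethoxyacetophenone
Conditions: MeI (1.1 equiv), K2CO3 (1.2 equiv), acetone, 45 °C
Reagents that add atoms: iodomethane, CI
Why: The chelated 2'-OH is unreactive toward MeI/K2CO3 under these mild conditions, so Williamson methylation takes place only at the 5'-OH.

Step 7
Reactants: 13 4'-(benzyloxy)-2'-hydroxy-5',6'-dimethoxyacetophenone; 8 3-[(3S)-4-hydroxy-3-methylbutyl]-4-methoxybenzaldehyde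
Product: 15 7-(benzyloxy)-3-hydroxy-2-{3-[(3S)-4-hydroxy-3-methylbutyl]-4-methoxyphenyl}-5,6-dimethoxy-4H-chromen-4-one, via 2'-hydroxychalcone 14 (not isolated)
Conditions: 8 (1.1 equiv), KOH (10 equiv), EtOH, 25 °C, 36 h; then MeOH, 0 °C, 30% H2O2 (6 equiv), 0 → 20 °C, 4 h; 2 M HCl
Reagents that add atoms: hydrogen peroxide, OO
Why: Claisen–Schmidt aldol condensation gives the (E)-2'-hydroxychalcone 14, and alkaline H2O2 (Algar–Flynn–Oyamada reaction) closes the pyranone ring by 6-endo attack of the 2'-phenoxide on the β-carbon (O1–C2 bond) with hydroxylation at C3 and in-situ dehydrogenation to the flavonol, the electron-rich 4-methoxyphenyl β-substituent favouring the 6-endo over the aurone-forming 5-exo mode; water is the only by-product and the side-chain stereocentre is not involved.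

Step 8
Reactants: 15 7-(benzyloxy)-3-hydroxy-2-{3-[(3S)-4-hydroxy-3-methylbutyl]-4-methoxyphenyl}-5,6-dimethoxy-4H-chromen-4-one
Product: 16 3,7-dihydroxy-2-{3-[(3S)-4-hydroxy-3-methylbutyl]-4-methoxyphenyl}-5,6-dimethoxy-4H-chromen-4-one (CNP0267774.1)
Conditions: H2 (1 atm), 10% Pd/C, EtOAc/MeOH 1:1, 25 °C
Reagents that add atoms: none
Why: Hydrogenolysis of the aryl benzyl ether on Pd/C is fast at 1 atm, while the tetrasubstituted C2=C3 bond of the flavonol, the aryl methyl ethers and the stereocentre are inert (O-debenzylation).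

**Compound list**

1 | 3-bromo-4-methoxybenzonitrile | COc1ccc(C#N)cc1Br | starting material
2 | 4-bromo-2-methylbut-1-ene | C=C(C)CCBr | starting material
3 | bromo(3-methylbut-3-en-1-yl)zinc | C=C(C)CC[Zn]Br | intermediate (not isolated)
4 | 4-methoxy-3-(3-methylbut-3-en-1-yl)benzonitrile | COc1ccc(C#N)cc1CCC(C)=C | intermediate
5 | 4-methoxy-3-[(3R)-3-methyl-4-(4,4,5,5-tetramethyl-1,3,2-dioxaborolan-2-yl)butyl]benzonitrile | COc1ccc(C#N)cc1CC[C@H](C)CB1OC(C)(C)C(C)(C)O1 | intermediate (not isolated)
6 | 3-[(3S)-4-hydroxy-3-methylbutyl]-4-methoxybenzonitrile | COc1ccc(C#N)cc1CC[C@H](C)CO | intermediate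
7 | 1-{3-[(3S)-4-{[bis(2-methylpropyl)alumanyl]oxy}-3-methylbutyl]-4-methoxyphenyl}-N-[bis(2-methylpropyl)alumanyl]methanimine | COc1ccc(C=N[Al](CC(C)C)CC(C)C)cc1CC[C@H](C)CO[Al](CC(C)C)CC(C)C | intermediate (not isolated)
8 | 3-[(3S)-4-hydroxy-3-methylbutyl]-4-methoxybenzaldehyde | COc1ccc(C=O)cc1CC[C@H](C)CO | intermediate
9 | 2',4'-dihydroxy-6'-methoxyacetophenone | CC(=O)c1c(O)cc(O)cc1OC | starting material
10 | 4'-(benzyloxy)-2'-hydroxy-6'-methoxyacetophenone | CC(=O)c1c(O)cc(OCc2ccccc2)cc1OC | intermediate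
11 | potassium 3-acetyl-6-(benzyloxy)-4-hydroxy-2-methoxyphenyl sulfate | CC(=O)c1c(O)cc(OCc2ccccc2)c(OS(=O)(=O)[O-])c1OC.[K+] | intermediate (not isolated)
12 | 4'-(benzyloxy)-2',5'-dihydroxy-6'-methoxyacetophenone | CC(=O)c1c(O)cc(OCc2ccccc2)c(O)c1OC | intermediate
13 | 4'-(benzyloxy)-2'-hydroxy-5',6'-dimethoxyacetophenone | CC(=O)c1c(O)cc(OCc2ccccc2)c(OC)c1OC | intermediate
14 | (E)-1-[4-(benzyloxy)-2-hydroxy-5,6-dimethoxyphenyl]-3-{3-[(3S)-4-hydroxy-3-methylbutyl]-4-methoxyphenyl}prop-2-en-1-one | COc1ccc(/C=C/C(=O)c2c(O)cc(OCc3ccccc3)c(OC)c2OC)cc1CC[C@H](C)CO | intermediate (not isolated)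
15 | 7-(benzyloxy)-3-hydroxy-2-{3-[(3S)-4-hydroxy-3-methylbutyl]-4-methoxyphenyl}-5,6-dimethoxy-4H-chromen-4-one | COc1ccc(-c2oc3cc(OCc4ccccc4)c(OC)c(OC)c3c(=O)c2O)cc1CC[C@H](C)CO | intermediate
16 | 3,7-dihydroxy-2-{3-[(3S)-4-hydroxy-3-methylbutyl]-4-methoxyphenyl}-5,6-dimethoxy-4H-chromen-4-one | COc1ccc(-c2oc3cc(O)c(OC)c(OC)c3c(=O)c2O)cc1CC[C@H](C)CO | target

**Step count and risks**

Total step count: 8. Longest linear sequence: 5 steps (4, 5, 6, 7, 8 from 9; equally 1, 2, 3, 7, 8 from 1).

The three steps most likely to fail: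

Step 2 (the proposed new method). The risk is insufficient enantioselectivity for methyl against a linear chain, or partial reduction of the nitrile by CuH. The fallback uses known chiral-pool chemistry; it sets out from aryl bromide 1 and comes back at alcohol 6, so compounds 2–5 are then not needed. Commercial methyl (R)-3-hydroxy-2-methylpropanoate is silylated (TBSCl, imidazole, CH2Cl2) to methyl (2R)-3-[(tert-butyldimethylsilyl)oxy]-2-methylpropanoate F1. This is reduced (DIBAL-H, CH2Cl2, −78 °C) to (2R)-3-[(tert-butyldimethylsilyl)oxy]-2-methylpropanal F2 and methylenated (Ph3P=CH2, THF, −78 → 0 °C) to tert-butyldimethyl{[(2S)-2-methylbut-3-en-1-yl]oxy}silane F3. Hydroboration with 9-BBN-H (THF, 25 °C) gives 9-{(3S)-4-[(tert-butyldimethylsilyl)oxy]-3-methylbutyl}-9-borabicyclo[3.3.1]nonane F4, which is coupled in the same pot with 1 (Pd(dppf)Cl2, aq K3PO4, THF/DMF, 60 °C, B-alkyl Suzuki–Miyaura) to 3-[(3S)-4-[(tert-butyldimethylsilyl)oxy]-3-methylbutyl]-4-methoxybenzonitrile F5. TBAF (THF) then gives 6, which also serves as the authentic sample for assigning the ligand antipode.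

Step 7. 2'-Hydroxychalcones with a 6'-methoxy group can divert to the aurone (5-exo closure) under Algar–Flynn–Oyamada conditions. The fallback sets out from chalcone 14, now isolated after the condensation stage, and comes back at 15. Cat. I2 in DMSO at 120 °C cyclises and dehydrogenates 14 to 7-(benzyloxy)-2-{3-[(3S)-4-hydroxy-3-methylbutyl]-4-methoxyphenyl}-5,6-dimethoxy-4H-chromen-4-one F6. Dimethyldioxirane (acetone, 0 °C) epoxidises its C2=C3 bond to 7-(benzyloxy)-2,3-epoxy-2-{3-[(3S)-4-hydroxy-3-methylbutyl]-4-methoxyphenyl}-5,6-dimethoxychroman-4-one F7 (both epoxide diastereomers), and cat. p-TsOH (CH2Cl2) opens the epoxide to 15.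

Step 5. Elbs oxidations typically stop at 30–45% conversion and the hydroquinone can over-oxidise. The fallback sets out from 10 and comes back at 12. Teuber oxidation with Fremy's salt (KH2PO4 buffer, acetone/H2O) gives 2-acetyl-5-(benzyloxy)-3-methoxycyclohexa-2,5-diene-1,4-dione F8, and Na2S2O4 (H2O/EtOAc) reduces it to 12.

**Further compounds**

F1 | step 2 | methyl (2R)-3-[(tert-butyldimethylsilyl)oxy]-2-methylpropanoate | COC(=O)[C@H](C)CO[Si](C)(C)C(C)(C)C
F2 | step 2 | (2R)-3-[(tert-butyldimethylsilyl)oxy]-2-methylpropanal | O=C[C@H](C)CO[Si](C)(C)C(C)(C)C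
F3 | step 2 | tert-butyldimethyl{[(2S)-2-methylbut-3-en-1-yl]oxy}silane | C=C[C@H](C)CO[Si](C)(C)C(C)(C)C
F4 | step 2 | 9-{(3S)-4-[(tert-butyldimethylsilyl)oxy]-3-methylbutyl}-9-borabicyclo[3.3.1]nonane | B1(CC[C@H](C)CO[Si](C)(C)C(C)(C)C)C2CCCC1CCC2
F5 | step 2 | 3-[(3S)-4-[(tert-butyldimethylsilyl)oxy]-3-methylbutyl]-4-methoxybenzonitrile | COc1ccc(C#N)cc1CC[C@H](C)CO[Si](C)(C)C(C)(C)C
F6 | step 7 | 7-(benzyloxy)-2-{3-[(3S)-4-hydroxy-3-methylbutyl]-4-methoxyphenyl}-5,6-dimethoxy-4H-chromen-4-one | COc1ccc(-c2cc(=O)c3c(OC)c(OC)c(OCc4ccccc4)cc3o2)cc1CC[C@H](C)CO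
F7 | step 7 | 7-(benzyloxy)-2,3-epoxy-2-{3-[(3S)-4-hydroxy-3-methylbutyl]-4-methoxyphenyl}-5,6-dimethoxychroman-4-one (both epoxide diastereomers) | COc1ccc(C23OC2C(=O)c2c(OC)c(OC)c(OCc4ccccc4)cc2O3)cc1CC[C@H](C)CO
F8 | step 5 | 2-acetyl-5-(benzyloxy)-3-methoxycyclohexa-2,5-diene-1,4-dione | CC(=O)C1=C(OC)C(=O)C(OCc2ccccc2)=CC1=O
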